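The 14-membered carbocycle (C1 ring-fusion CH, C2 lactone O–CH, C6 acetoxy CH, C14 carbinol CH) is cut at C6–C7. The key step exploits the C6 stereocentre standing on the E-C7=C8 alkene whose C8 methyl is cis to C6: syn methylalumination of the terminal alkyne of fragment 2 builds C8–CH3 and the alkenyl metal, and a titanium–BINOL catalyst adds it to the C6 aldehyde of fragment 1, forming C6–C7 and setting C6 in one flask. Fragment 1 is a β,γ-unsaturated aldehyde with the silylated C2 carbinol and a vinyl group; fragment 2 is an enyne ending in a vinyl group. Metathesis then closes C1=C14, whose epoxide builds the lactone.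

Key step: step 12

Remark on numbering: ring locants C1–C14 are those defined above, and Cα is the lactone carbon that carries the exocyclic methylene. Acyclic compounds are named by their own chain numbering.

Assumption on the sense of induction: by analogy with titanium–BINOLate organozinc additions, (R)-configured biaryldiol ligands are taken to deliver the carbon nucleophile to the Re face of the aldehyde. The antipodal ligands are equally available should the opposite sense be met.

Remark on descriptors: C2 keeps one spatial arrangement throughout. Its descriptor is R while C3 outranks C1 (10–13, 22–25) and S once C1 carries oxygen or Cα (26, 28–30). C1 is S in 26 and formally R in 28 for the same reason.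

Step 1
Reactants: 1 but-3-yn-1-ol
Product: 2 1-[(but-3-yn-1-yloxy)methyl]-4-methoxybenzene
Conditions: NaH, 4-methoxybenzyl chloride, Bu4NI (cat.), THF, 0 °C → rt
Reagents that add atoms: 4-methoxybenzyl chloride, COc1ccc(CCl)cc1
Why: Williamson etherification, in which NaH deprotonates only the hydroxyl (the alkyne C–H is far less acidic) and the alkoxide displaces the benzylic chloride.

Step 2
Reactants: 2 1-[(but-3-yn-1-yloxy)methyl]-4-methoxybenzene; 3 trimethylaluminium; 4 formaldehyde (as paraformaldehyde)
Product: 7 (2E)-5-[(4-methoxyphenyl)methoxy]-3-methylpent-2-en-1-ol, via alkenyldimethylalane 5 (not isolated), via lithium alkenylalanate 6 (not isolated)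
Conditions: AlMe3, Cp2ZrCl2 (0.25 equiv), CH2Cl2, rt; volatiles removed; n-BuLi, hexane/THF, −78 → 0 °C; (CH2O)n, rt
Reagents that add atoms: trimethylaluminium (3), C[Al](C)C; formaldehyde (4), C=O
Why: Negishi zirconium-catalysed methylalumination adds CH3 and Al syn across the alkyne with methyl on the internal carbon, and the butyl-activated alanate 6 passes the alkenyl group to formaldehyde with retention, so the hydroxymethyl group ends cis to the new methyl (2E).

Step 3
Reactants: 7 (2E)-5-[(4-methoxyphenyl)methoxy]-3-methylpent-2-en-1-ol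
Product: 8 (2E)-5-[(4-methoxyphenyl)methoxy]-3-methylpent-2-enal
Conditions: MnO2, CH2Cl2, rt
Reagents that add atoms: none
Why: MnO2 is a mild heterogeneous oxidant selective for allylic alcohols and should stop at the E-enal without double-bond migration.

Step 4
Reactants: 8 (2E)-5-[(4-methoxyphenyl)methoxy]-3-methylpent-2-enal; 9 vinylmagnesium bromide
Product: 10 (3R,4E)-7-[(4-methoxyphenyl)methoxy]-5-methylhepta-1,4-dien-3-ol
Conditions: Ti(OiPr)4 (excess), (R)-3-(3,5-diphenylphenyl)-5,5′,6,6′,7,7′,8,8′-octahydro-1,1′-bi-2-naphthol (5 mol%), CH2=CHMgBr premixed with Ti(OiPr)4 and added slowly, CH2Cl2, 0 °C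
Reagents that add atoms: vinylmagnesium bromide (9), C=C[Mg]Br
Why: Catalytic enantioselective addition of a Grignard-derived organotitanium reagent to an aldehyde: CH2=CHTi(OiPr)3 adds 1,2 to the enal inside the chiral titanium biaryldiolate, and the (R)-ligand should expose the Re face of the formyl group, which gives the 3R carbinol (the later C2).

Step 5
Reactants: 10 (3R,4E)-7-[(4-methoxyphenyl)methoxy]-5-methylhepta-1,4-dien-3-ol
Product: 11 tert-butyl{[(3R,4E)-7-[(4-methoxyphenyl)methoxy]-5-methylhepta-1,4-dien-3-yl]oxy}dimethylsilane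
Conditions: t-BuMe2SiCl, imidazole, DMF, rt
Reagents that add atoms: tert-butyldimethylsilyl chloride, CC(C)(C)[Si](C)(C)Cl
Why: Imidazole-promoted silylation of the secondary alcohol at oxygen, under non-acidic conditions that leave the doubly allylic stereocentre untouched.

Step 6
Reactants: 11 tert-butyl{[(3R,4E)-7-[(4-methoxyphenyl)methoxy]-5-methylhepta-1,4-dien-3-yl]oxy}dimethylsilane
Product: 12 (3E,5R)-5-[(tert-butyldimethylsilyl)oxy]-3-methylhepta-3,6-dien-1-ol
Conditions: DDQ, CH2Cl2/pH 7 buffer, 0 °C
Reagents that add atoms: none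
Why: Oxidative cleavage of the electron-rich 4-methoxybenzyl ether by DDQ (hydride abstraction, then hydrolysis of the oxocarbenium ion) frees the primary alcohol, while the silyl ether and the alkenes should be inert at 0 °C.

Step 7
Reactants: 12 (3E,5R)-5-[(tert-butyldimethylsilyl)oxy]-3-methylhepta-3,6-dien-1-ol
Product: 13 (3E,5R)-5-[(tert-butyldimethylsilyl)oxy]-3-methylhepta-3,6-dienal (fragment 1)
Conditions: Dess–Martin periodinane, NaHCO3, CH2Cl2, 0 °C; used crude at once
Reagents that add atoms: none
Why: Buffered Dess–Martin oxidation is non-basic enough to give the β,γ-unsaturated aldehyde without migration of the C3=C4 alkene into conjugation.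

Step 8
Reactants: 14 pent-4-yn-1-ol; 15 ethyl 2-(triphenylphosphoranylidene)propanoate
Product: 17 ethyl (2E)-2-methylhept-2-en-6-ynoate, via pent-4-ynal 16 (not isolated)
Conditions: PhI(OAc)2, (2,2,6,6-tetramethylpiperidin-1-yl)oxyl (10 mol%), CH2Cl2, rt; then 15, rt
Reagents that add atoms: ethyl 2-(triphenylphosphoranylidene)propanoate (15), CCOC(=O)C(C)=P(c1ccccc1)(c1ccccc1)c1ccccc1
Why: Tandem oxoammonium oxidation and Wittig olefination avoids isolating the volatile aldehyde 16, and the stabilised α-methyl ylide should give the E-trisubstituted enoate.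

Step 9
Reactants: 17 ethyl (2E)-2-methylhept-2-en-6-ynoate
Product: 18 (2E)-2-methylhept-2-en-6-yn-1-ol
Conditions: i-Bu2AlH, CH2Cl2, −78 °C
Reagents that add atoms: none
Why: The aluminium hydride reduces the conjugated ester 1,2 to the allylic alcohol at low temperature without touching the alkyne or the alkene geometry.

Step 10
Reactants: 18 (2E)-2-methylhept-2-en-6-yn-1-ol
Product: 19 (5E)-7-bromo-6-methylhept-5-en-1-yne
Conditions: CBr4, PPh3, CH2Cl2, 0 °C
Reagents that add atoms: carbon tetrabromide, BrC(Br)(Br)Br
Why: Appel bromination displaces the oxyphosphonium group at the primary carbon in an SN2 manner, so neither allylic transposition nor loss of E geometry is expected.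

Step 11
Reactants: 19 (5E)-7-bromo-6-methylhept-5-en-1-yne; 9 vinylmagnesium bromide
Product: 20 (5E)-6-methylnona-5,8-dien-1-yne (fragment 2)
Conditions: CH2=CHMgBr (2.5 equiv), CuI (10 mol%), THF, −30 → 0 °C
Reagents that add atoms: vinylmagnesium bromide (9), C=C[Mg]Br
Why: Copper-catalysed Grignard substitution of the primary allylic bromide at the α-carbon (SN2 mode, favoured by a rapidly formed diorganocuprate in THF) keeps the E alkene, and the excess Grignard reagent covers any deprotonation of the alkyne C–H, which work-up restores.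

Step 12
Reactants: 20 (5E)-6-methylnona-5,8-dien-1-yne (fragment 2); 3 trimethylaluminium; 13 (3E,5R)-5-[(tert-butyldimethylsilyl)oxy]-3-methylhepta-3,6-dienal (fragment 1)
Product: 22 (3R,4E,7S,8E,12E)-3-[(tert-butyldimethylsilyl)oxy]-5,9,13-trimethylhexadeca-1,4,8,12,15-pentaen-7-ol, via alkenyldimethylalane 21 (not isolated)
Conditions: 20 (1.5 equiv), AlMe3 (2 equiv), Cp2ZrCl2 (0.25 equiv), CH2Cl2, rt; volatiles and free AlMe3 removed in vacuo; toluene, Ti(OiPr)4 (3 equiv), (R)-1,1′-bi-2-naphthol (20 mol%), then 13, 0 °C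
Reagents that add atoms: trimethylaluminium (3), C[Al](C)C
Why: Zirconocene-assisted syn carbometalation puts methyl on the internal C8 and aluminium on the terminal C7, so alkenylalane 21 already has the E-C7=C8 geometry; the alkenyl group then passes to the chiral titanium–BINOLate, which activates aldehyde 13 and transfers C7 with retention of alkene geometry. The closest known reaction types are Negishi methylalumination with direct aldehyde trapping and titanium–BINOL-catalysed enantioselective additions of alkenylaluminium reagents to aldehydes. No ring is closed. The new C6 stereocentre (C7 of the chain name) is set by the catalyst: the (R)-ligand should deliver C7 to the Re face of the formyl group, giving 6S, while the remote C2 centre exerts no useful bias. The step needs chemoselectivity for the alkyne over the C14 vinyl and C11=C12 alkenes (alkynes are carbometalated far faster by Cp2ZrCl2/AlMe3), alkenyl over methyl transfer (secured by the sp2 transfer preference and by stripping free AlMe3), and survival of the β,γ-unsaturated aldehyde (only Lewis-acidic, non-basic species are present and the aldehyde is used fresh).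

Step 13
Reactants: 22 (3R,4E,7S,8E,12E)-3-[(tert-butyldimethylsilyl)oxy]-5,9,13-trimethylhexadeca-1,4,8,12,15-pentaen-7-ol
Product: 23 (3R,4E,7S,8E,12E)-3-[(tert-butyldimethylsilyl)oxy]-5,9,13-trimethylhexadeca-1,4,8,12,15-pentaen-7-yl acetate
Conditions: Ac2O, pyridine, 4-(dimethylamino)pyridine (cat.), CH2Cl2, rt
Reagents that add atoms: acetic anhydride, CC(=O)OC(C)=O
Why: Nucleophile-catalysed acylation of the secondary allylic alcohol at oxygen, so the C6 configuration is retained.

Step 14
Reactants: 23 (3R,4E,7S,8E,12E)-3-[(tert-butyldimethylsilyl)oxy]-5,9,13-trimethylhexadeca-1,4,8,12,15-pentaen-7-yl acetate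
Product: 24 (2R,6S)-2-[(tert-butyldimethylsilyl)oxy]-4,8,12-trimethyl 14-membered carbocyclic tetraene 6-acetate with E alkenes at C1=C14, C3=C4, C7=C8 and C11=C12 (ring locants)
Conditions: second-generation Grubbs catalyst RuCl2(H2IMes)(PCy3)(=CHPh) (10 mol%), CH2Cl2 (1 mM), 40 °C
Reagents that add atoms: none
Why: Ring-closing olefin metathesis: only the two monosubstituted vinyl groups engage the ruthenium carbene readily, the E-trisubstituted alkenes cannot be drawn into small rings, and high dilution with loss of ethene should drive closure of the 14-membered ring to the less strained E-C1=C14 alkene.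

Step 15
Reactants: 24 macrocyclic silyl ether acetate
Product: 25 (2R,6S)-2-hydroxy-4,8,12-trimethyl 14-membered carbocyclic tetraene 6-acetate (E at C1=C14, C3=C4, C7=C8, C11=C12)
Conditions: Bu4NF, AcOH, THF, 0 °C → rt
Reagents that add atoms: none
Why: Fluoride-mediated desilylation driven by the strong Si–F bond, with acetic acid buffering to keep the C6 acetate from base-induced cleavage.

Step 16
Reactants: 25 macrocyclic allylic alcohol
Product: 26 (1S,2S,6S,14S)-1,14-epoxy-2-hydroxy-4,8,12-trimethyl 14-membered carbocyclic triene 6-acetate (trans epoxide, epoxide oxygen anti to the C2 hydroxyl)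
Conditions: Ti(OiPr)4, L-(+)-diisopropyl tartrate, t-BuOOH, 4 Å molecular sieves, CH2Cl2, −20 °C
Reagents that add atoms: tert-butyl hydroperoxide, CC(C)(C)OO
Why: Katsuki–Sharpless epoxidation: with the L-(+)-tartrate the E-C1=C14 arm of this carbinol is the matched one and takes oxygen anti to the C2 hydroxyl, which sets C1 and C14; the C3=C4 arm is mismatched and further slowed by allylic 1,3-strain from the C4 methyl cis to C2, and the remaining alkenes lack a directing hydroxyl.

Step 17
Reactants: 26 epoxy alcohol; 27 diethylphosphonoacetic acid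
Product: 28 (1R,2S,6S,14S)-6-acetoxy-1,14-epoxy-4,8,12-trimethyl 14-membered carbocyclic trien-2-yl (diethoxyphosphoryl)acetate
Conditions: (EtO)2P(O)CH2CO2H, dicyclohexylcarbodiimide, 4-(dimethylamino)pyridine (cat.), CH2Cl2, 0 °C → rt
Reagents that add atoms: diethylphosphonoacetic acid (27), CCOP(=O)(CC(=O)O)OCC
Why: Steglich esterification acylates the secondary epoxy alcohol at oxygen under neutral conditions that spare the epoxide and all stereocentres.

Step 18
Reactants: 28 epoxy phosphonoacetate; 4 formaldehyde (as paraformaldehyde)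
Product: 30 Kericembrenolide D, via α-phosphono lactone 29 (not isolated)
Conditions: KOt-Bu (1.05 equiv), THF, 0 °C → rt; then (CH2O)n, rt; NH4Cl quench
Reagents that add atoms: formaldehyde (4), C=O
Why: The phosphonate-stabilised carbanion opens the epoxide at C1 in a 5-exo mode (the topology of the classical cyclisations of 2,3-epoxy alcohol carbamates) with inversion at C1, giving the trans-fused lactone and a C14 alkoxide of retained configuration; proton transfer then forms the phosphonate anion of 29, which undergoes Horner–Wadsworth–Emmons olefination with formaldehyde.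

Compound list
1 | but-3-yn-1-ol | C#CCCO | starting material
2 | 1-[(but-3-yn-1-yloxy)methyl]-4-methoxybenzene | C#CCCOCc1ccc(OC)cc1 | intermediate
3 | trimethylaluminium | C[Al](C)C | starting material
4 | formaldehyde (used as paraformaldehyde) | C=O | starting material
5 | {(1E)-4-[(4-methoxyphenyl)methoxy]-2-methylbut-1-en-1-yl}dimethylalane | C[Al](C)/C=C(\C)CCOCc1ccc(OC)cc1 | intermediate (not isolated)
6 | lithium butyl{(1E)-4-[(4-methoxyphenyl)methoxy]-2-methylbut-1-en-1-yl}dimethylalanate | [Li+].CCCC[Al-](C)(C)/C=C(\C)CCOCc1ccc(OC)cc1 | intermediate (not isolated)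
7 | (2E)-5-[(4-methoxyphenyl)methoxy]-3-methylpent-2-en-1-ol | OC/C=C(\C)CCOCc1ccc(OC)cc1 | intermediate
8 | (2E)-5-[(4-methoxyphenyl)methoxy]-3-methylpent-2-enal | O=C/C=C(\C)CCOCc1ccc(OC)cc1 | intermediate
9 | vinylmagnesium bromide | C=C[Mg]Br | starting material
10 | (3R,4E)-7-[(4-methoxyphenyl)methoxy]-5-methylhepta-1,4-dien-3-ol | C=C[C@@H](O)/C=C(\C)CCOCc1ccc(OC)cc1 | intermediate
11 | tert-butyl{[(3R,4E)-7-[(4-methoxyphenyl)methoxy]-5-methylhepta-1,4-dien-3-yl]oxy}dimethylsilane | C=C[C@@H](O[Si](C)(C)C(C)(C)C)/C=C(\C)CCOCc1ccc(OC)cc1 | intermediate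
12 | (3E,5R)-5-[(tert-butyldimethylsilyl)oxy]-3-methylhepta-3,6-dien-1-ol | OCC/C(C)=C/[C@H](O[Si](C)(C)C(C)(C)C)C=C | intermediate
13 | (3E,5R)-5-[(tert-butyldimethylsilyl)oxy]-3-methylhepta-3,6-dienal (fragment 1) | O=CC/C(C)=C/[C@H](O[Si](C)(C)C(C)(C)C)C=C | intermediate
14 | pent-4-yn-1-ol | C#CCCCO | starting material
15 | ethyl 2-(triphenylphosphoranylidene)propanoate | CCOC(=O)C(C)=P(c1ccccc1)(c1ccccc1)c1ccccc1 | starting material
16 | pent-4-ynal | C#CCCC=O | intermediate (not isolated)
17 | ethyl (2E)-2-methylhept-2-en-6-ynoate | C#CCC/C=C(\C)C(=O)OCC | intermediate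
18 | (2E)-2-methylhept-2-en-6-yn-1-ol | C#CCC/C=C(\C)CO | intermediate
19 | (5E)-7-bromo-6-methylhept-5-en-1-yne | C#CCC/C=C(\C)CBr | intermediate
20 | (5E)-6-methylnona-5,8-dien-1-yne (fragment 2) | C#CCC/C=C(\C)CC=C | intermediate
21 | dimethyl[(1E,5E)-2,6-dimethylnona-1,5,8-trien-1-yl]alane | C[Al](C)/C=C(\C)CC/C=C(\C)CC=C | intermediate (not isolated)
22 | (3R,4E,7S,8E,12E)-3-[(tert-butyldimethylsilyl)oxy]-5,9,13-trimethylhexadeca-1,4,8,12,15-pentaen-7-ol | C=C[C@@H](O[Si](C)(C)C(C)(C)C)/C=C(\C)C[C@H](O)/C=C(\C)CC/C=C(\C)CC=C | intermediate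
23 | (3R,4E,7S,8E,12E)-3-[(tert-butyldimethylsilyl)oxy]-5,9,13-trimethylhexadeca-1,4,8,12,15-pentaen-7-yl acetate | C=C[C@@H](O[Si](C)(C)C(C)(C)C)/C=C(\C)C[C@H](OC(C)=O)/C=C(\C)CC/C=C(\C)CC=C | intermediate
24 | (2R,6S)-2-silyloxy 6-acetate macrocycle, E at C1=C14, C3=C4, C7=C8, C11=C12 | C1/C=C(\C)C/C=C/[C@@H](O[Si](C)(C)C(C)(C)C)/C=C(\C)C[C@H](OC(C)=O)/C=C(\C)C1 | intermediate
25 | (2R,6S)-2-hydroxy 6-acetate macrocycle, E at C1=C14, C3=C4, C7=C8, C11=C12 | C1/C=C(\C)C/C=C/[C@@H](O)/C=C(\C)C[C@H](OC(C)=O)/C=C(\C)C1 | intermediate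
26 | (1S,2S,6S,14S)-1,14-epoxy-2-hydroxy 6-acetate macrocycle | C1/C=C(\C)C[C@@H]2O[C@H]2[C@@H](O)/C=C(\C)C[C@H](OC(C)=O)/C=C(\C)C1 | intermediate
27 | diethylphosphonoacetic acid | CCOP(=O)(CC(=O)O)OCC | starting material
28 | (1R,2S,6S,14S)-1,14-epoxy 6-acetate macrocycle 2-(diethoxyphosphoryl)acetate | C1/C=C(\C)C[C@@H]2O[C@H]2[C@@H](OC(=O)CP(=O)(OCC)OCC)/C=C(\C)C[C@H](OC(C)=O)/C=C(\C)C1 | intermediate
29 | (1S,2S,6S,14S)-α-(diethoxyphosphoryl) trans-fused lactone with free C14 hydroxyl (Cα epimers or anion) | CCOP(=O)(OCC)C1C(=O)O[C@H]2/C=C(\C)C[C@H](OC(C)=O)/C=C(\C)CC/C=C(\C)C[C@H](O)[C@H]12 | intermediate (not isolated)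
30 | Kericembrenolide D, (1S,2S,6S,14S) | C=C1C(=O)O[C@H]2/C=C(\C)C[C@H](OC(C)=O)/C=C(\C)CC/C=C(\C)C[C@H](O)[C@H]12 | target

Total step count: 18. Longest linear sequence: 14 steps (steps 1–7, then 12–18).

Steps most likely to fail

Step 12. Methyl instead of alkenyl transfer to the aldehyde, drift of the β,γ-unsaturated aldehyde into conjugation, or weak facial discrimination at C6 could erode the coupling. The fallback sets out from 20: methylalumination as before, followed by iodinolysis with I2, gives (1E,5E)-1-iodo-2,6-dimethylnona-1,5,8-triene F1. A Nozaki–Hiyama–Kishi coupling of F1 with aldehyde 13 (CrCl2, catalytic NiCl2, a chiral oxazoline–sulfonamide ligand of the Kishi type, THF) then forms the same C6–C7 bond under conditions known to tolerate enolisable aldehydes. The route is rejoined at 22.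

Step 18. The stabilised phosphonate carbanion may open the epoxide too slowly, and the basic medium may then cleave the C6 acetate or move the lactone acyl group to the C14 oxygen. The fallback sets out from 26: esterification with 2-(trimethylsilyl)ethyl hydrogen malonate (dicyclohexylcarbodiimide, 4-(dimethylamino)pyridine) gives the mixed malonate F3. Its softer and more acidic malonate anion (Cs2CO3, MeCN) should close the ring at C1 to the α-[2-(trimethylsilyl)ethoxycarbonyl] lactone F4. Fluoride (tris(dimethylamino)sulfonium difluorotrimethylsilicate) unmasks the α-carboxy lactone F5, and decarboxylative Mannich methylenation (aqueous formaldehyde, Et2NH) rejoins the route at 30.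

Step 14. Slow initiation beside the bulky silyl ether, oligomerisation, or poor E/Z control at C1=C14 could spoil the macrocyclisation. The fallback sets out from 23: the silyl group is removed first (Bu4NF, AcOH, THF) to give (3R,4E,7S,8E,12E)-3-hydroxy-5,9,13-trimethylhexadeca-1,4,8,12,15-pentaen-7-yl acetate F2. The ring is then closed on this unhindered free allylic alcohol with RuCl2(H2IMes)(PCy3)(=CHPh) under high dilution, where the hydroxyl can assist the carbene. The route is rejoined at 25.

Further compounds
F1 | step 12 | (1E,5E)-1-iodo-2,6-dimethylnona-1,5,8-triene | I/C=C(\C)CC/C=C(\C)CC=C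
F2 | step 14 | (3R,4E,7S,8E,12E)-3-hydroxy-5,9,13-trimethylhexadeca-1,4,8,12,15-pentaen-7-yl acetate | C=C[C@@H](O)/C=C(\C)C[C@H](OC(C)=O)/C=C(\C)CC/C=C(\C)CC=C
F3 | step 18 | epoxy macrocycle 2-[2-(trimethylsilyl)ethyl malonate] | C1/C=C(\C)C[C@@H]2O[C@H]2[C@@H](OC(=O)CC(=O)OCC[Si](C)(C)C)/C=C(\C)C[C@H](OC(C)=O)/C=C(\C)C1
F4 | step 18 | α-[2-(trimethylsilyl)ethoxycarbonyl] trans-fused lactone with free C14 hydroxyl | C[Si](C)(C)CCOC(=O)C1C(=O)O[C@H]2/C=C(\C)C[C@H](OC(C)=O)/C=C(\C)CC/C=C(\C)C[C@H](O)[C@H]12
F5 | step 18 | α-carboxy trans-fused lactone with free C14 hydroxyl | OC(=O)C1C(=O)O[C@H]2/C=C(\C)C[C@H](OC(C)=O)/C=C(\C)CC/C=C(\C)C[C@H](O)[C@H]12
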